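Retrosynthesis: the O7–prenyl bond is cut first. The C4 ketone is then taken back to a carbinol, so that the oxygens on C3 and C4 of ring C become a cis-diol.
The diol is traced to the C3=C4 alkene of a (2S)-2-aryl-2H-chromene. The C2–C1' bond to ring B is cut last, giving a 2-ethoxychromene and an arylboronate.
Enabling feature: O3 and O4 sit on adjacent carbons of ring C next to C2. The aryl group on C2 (ring B) covers one face of the C3=C4 bond, so both oxygens can arrive together from the open face.
Forward: ring C is closed first as a coumarin on ring A (phloroglucinol) and ring B is joined at C2. C3/C4 are then dihydroxylated, O3 is masked, C4 is oxidised, all benzyl groups are removed and O7 is prenylated last.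
Stereochemistry: C2 comes from a tartaric-acid-derived catalyst in the boronate addition, C3 is relayed from C2 in the dihydroxylation, and the C4 centre is transient.
Key step: step 9

Assumption: the absolute sense of induction in step 8 has to be confirmed in a trial run. The catalyst can be made from L- or D-tartaric acid, both commercial, and the enantiomer that delivers (2S)-14 is used.

Step 1
Reactants: 1 phloroglucinol; 2 ethyl propiolate
Product: 3 5,7-dihydroxycoumarin
Conditions: ZnCl2, neat, 100 °C
Reagents that add atoms: none
Why: Pechmann-type condensation, in which ZnCl2-promoted hydroarylation of the alkyne by the very electron-rich ring and lactonisation with loss of ethanol close the pyranone ring, the threefold symmetry of 1 leaving only one possible regioisomer.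

Step 2
Reactants: 3 5,7-dihydroxycoumarin
Product: 4 5,7-bis(benzyloxy)coumarin
Conditions: BnBr, K2CO3, DMF, 60 °C
Reagents that add atoms: benzyl bromide, BrCc1ccccc1
Why: Williamson etherification of both phenols, giving benzyl ethers that tolerate hydride, mild acid, OsO4 and periodinane and leave together by hydrogenolysis before the prenyl group is introduced.

Step 3
Reactants: 4 5,7-bis(benzyloxy)coumarin
Product: 5 5,7-bis(benzyloxy)-2H-chromen-2-ol (racemic lactol)
Conditions: i-Bu2AlH, CH2Cl2, −78 °C
Reagents that add atoms: none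
Why: Partial lactone-to-lactol reduction with i-Bu2AlH, a standard entry to 2H-chromen-2-ols from coumarins, in which the aluminium hemiacetal formed at −78 °C does not collapse before the quench, so a second hydride transfer is avoided; the new C2 centre is of no consequence because it is ionised later.

Step 4
Reactants: 5 5,7-bis(benzyloxy)-2H-chromen-2-ol
Product: 6 5,7-bis(benzyloxy)-2-ethoxy-2H-chromene (racemic acetal)
Conditions: EtOH, PPTS (cat.), 3 Å MS, rt
Reagents that add atoms: ethanol, CCO
Why: Acid-catalysed acetalisation of the lactol, in which the C2 hydroxyl, activated by O1 and the donor ring A, is exchanged for ethoxy under very mild acid while the sieves take up the water; C2 stays racemic, which does not matter.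

Step 5
Reactants: 7 4-bromo-2-methoxyphenol
Product: 8 1-(benzyloxy)-4-bromo-2-methoxybenzene
Conditions: BnBr, K2CO3, acetone, reflux
Reagents that add atoms: benzyl bromide, BrCc1ccccc1
Why: Williamson etherification that masks the acidic phenol before metalation with the same protecting group as on ring A.

Step 6
Reactants: 8 1-(benzyloxy)-4-bromo-2-methoxybenzene
Product: 11 [4-(benzyloxy)-3-methoxyphenyl]boronic acid, via aryllithium 9 (not isolated), via lithium aryltriisopropoxyborate 10 (not isolated)
Conditions: n-BuLi, THF, −78 °C; B(Oi-Pr)3, −78 °C to rt; 1 M HCl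
Reagents that add atoms: n-butyllithium, [Li]CCCC (lithium of 9 and 10 only); triisopropyl borate, CC(C)OB(OC(C)C)OC(C)C; water, O
Why: Bromine–lithium exchange followed by electrophilic borylation and hydrolysis, the standard aryl bromide to boronic acid sequence, which the benzyl and methyl ethers tolerate at −78 °C.

Step 7
Reactants: 11 [4-(benzyloxy)-3-methoxyphenyl]boronic acid
Product: 12 diethyl [4-(benzyloxy)-3-methoxyphenyl]boronate (used crude, moisture-sensitive)
Conditions: EtOH, toluene, reflux, azeotropic removal of water
Reagents that add atoms: ethanol, CCO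
Why: Reversible esterification of a boronic acid driven by removal of water, which supplies the labile ethoxy ligands that the chiral catalyst must displace in the next step.

Step 8
Reactants: 6 5,7-bis(benzyloxy)-2-ethoxy-2H-chromene; 12 diethyl [4-(benzyloxy)-3-methoxyphenyl]boronate
Product: 14 (2S)-5,7-bis(benzyloxy)-2-[4-(benzyloxy)-3-methoxyphenyl]-2H-chromene, via 5,7-bis(benzyloxy)chromenylium ion 13 (not isolated)
Conditions: 4-(dibenzylamino)-2,3-dihydroxy-4-oxobutanoic acid (tartaric acid monoamide, cat.), Yb(OTf)3 (cat.), EtOAc, −20 °C, dark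
Reagents that add atoms: none
Why: Enantioselective addition of an aryl boronate to a chromene acetal under combined chiral Brønsted acid and Lewis acid catalysis, in which the dihydroxy acid displaces the ethoxy groups of 12 at boron, Yb(OTf)3 helps to ionise 6 to the planar cation 13, and the electron-rich aryl group migrates from the chiral borate counter-ion to one face of C2, so that the catalyst sets C2 (2S in 14, the same spatial arrangement as 2R in the target).

Step 9
Reactants: 14 (2S)-5,7-bis(benzyloxy)-2-[4-(benzyloxy)-3-methoxyphenyl]-2H-chromene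
Product: 16 (2R,3S,4S)-5,7-bis(benzyloxy)-2-[4-(benzyloxy)-3-methoxyphenyl]-3,4-dihydro-2H-chromene-3,4-diol (2,3-trans-3,4-cis), via cyclic osmate ester 15 (not isolated)
Conditions: OsO4 (cat.), NMO, acetone/H2O, 0 °C to rt, dark
Reagents that add atoms: osmium tetroxide, O=[Os](=O)(=O)=O; N-methylmorpholine N-oxide, C[N+]1([O-])CCOCC1; water, O
Why: OsO4 adds to the C3=C4 bond of 14 in a concerted, suprafacial [3+2] cycloaddition to give the hexavalent osmate ester 15, which water hydrolyses to the cis-diol while NMO returns osmium to the octavalent state. The closest known reaction type is the catalytic OsO4/NMO syn-dihydroxylation of flav-3-enes, which delivers 2,3-trans-3,4-cis-flavan-3,4-diols. No ring of the product is closed; the five-membered osmate ring of 15 is only transient. C3 and C4 are both controlled by the C2 stereocentre: the aryl group on C2 of the half-chair ring C shields its own face, so osmium approaches from the other face, placing O3 trans to ring B (3S here, 3R once C4 is a ketone) and O4 cis to O3 (4S). The step needs facial selectivity, secured by that single allylic substituent, and chemoselectivity, secured because the electron-rich styrene-type C3=C4 bond is the only alkene present (the prenyl group is held back and benzyl ethers are inert to OsO4). The neutral medium and exclusion of light protect the acid-labile C4 carbinol and the C2 centre of the 2H-chromene.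

Step 10
Reactants: 16 (2R,3S,4S)-flavan-3,4-diol tribenzyl ether
Product: 17 (2R,3S,4S)-3,5,7-tris(benzyloxy)-2-[4-(benzyloxy)-3-methoxyphenyl]-3,4-dihydro-2H-chromen-4-ol
Conditions: BnBr, Ag2O, Ph2BOCH2CH2NH2 (cat.), MeCN, 40 °C
Reagents that add atoms: benzyl bromide, BrCc1ccccc1
Why: Borinic-acid-catalysed regioselective mono-O-alkylation of a cis-1,2-diol, in which the catalyst binds O3 and O4 as a tetracoordinate borinate and the equatorial, less encumbered O3 is benzylated rather than the pseudo-axial O4 next to the 5-benzyloxy group; this removes the need for a benzylic-selective oxidant (MnO2 tends to cleave cis-diols, and hydride abstractors need a C4–H bond aligned with ring A, whereas in 16 it is pseudo-equatorial).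

Step 11
Reactants: 17 3-O-benzyl flavan-4-ol
Product: 18 (2R,3R)-3,5,7-tris(benzyloxy)-2-[4-(benzyloxy)-3-methoxyphenyl]-2,3-dihydro-4H-chromen-4-one
Conditions: Dess–Martin periodinane, NaHCO3, CH2Cl2, 0 °C to rt
Reagents that add atoms: none
Why: Dess–Martin oxidation of the only free hydroxyl, which needs no benzylic alignment of the C4–H bond; the bicarbonate buffer shields the ionisable C4 carbinol and the C3 centre alpha to the new ketone, and C2 and C3 are untouched (C3 becomes 3R by a change of priorities only).

Step 12
Reactants: 18 tetra-O-benzyl dihydroflavonol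
Product: 19 (2R,3R)-3,5,7-trihydroxy-2-(4-hydroxy-3-methoxyphenyl)-2,3-dihydro-4H-chromen-4-one (3'-O-methyltaxifolin)
Conditions: H2 (1 atm), Pd(OH)2/C, THF/MeOH, rt
Reagents that add atoms: none
Why: Catalytic hydrogenolysis of the three aryl benzyl ethers and the C3 alkyl benzyl ether, as practised on perbenzylated dihydroflavonols; the donor-substituted C4 ketone (hydrogen-bonded once O5 is free) and the C2–O1 bond are reduced much more slowly, so the reaction is stopped after uptake of four equivalents of hydrogen.

Step 13
Reactants: 19 3'-O-methyltaxifolin; 20 prenyl bromide (1.05 equiv)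
Product: 21 (2R,3R)-3,5-dihydroxy-2-(4-hydroxy-3-methoxyphenyl)-7-[(3-methylbut-2-en-1-yl)oxy]-2,3-dihydro-4H-chromen-4-one (target)
Conditions: K2CO3 (1.0 equiv), acetone, argon, rt
Reagents that add atoms: none
Why: Williamson etherification under acidity control, in which the 7-OH, a vinylogous acid para to the C4 carbonyl, is by far the most acidic hydroxyl, so one equivalent of weak base generates only the 7-phenoxide while the 5-OH is locked in a hydrogen bond to the carbonyl, the guaiacol-type 4'-OH stays protonated and the 3-OH is an alcohol; room temperature and argon guard C2 and C3 against epimerisation and ring C against aerobic dehydrogenation.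

Compound list
1 | phloroglucinol (benzene-1,3,5-triol) | Oc1cc(O)cc(O)c1 | starting material
2 | ethyl propiolate | C#CC(=O)OCC | starting material
3 | 5,7-dihydroxycoumarin | O=c1ccc2c(O)cc(O)cc2o1 | intermediate
4 | 5,7-bis(benzyloxy)coumarin | O=c1ccc2c(OCc3ccccc3)cc(OCc3ccccc3)cc2o1 | intermediate
5 | 5,7-bis(benzyloxy)-2H-chromen-2-ol (racemic) | OC1C=Cc2c(OCc3ccccc3)cc(OCc3ccccc3)cc2O1 | intermediate
6 | 5,7-bis(benzyloxy)-2-ethoxy-2H-chromene (racemic) | CCOC1C=Cc2c(OCc3ccccc3)cc(OCc3ccccc3)cc2O1 | intermediate
7 | 4-bromo-2-methoxyphenol (4-bromoguaiacol) | COc1cc(Br)ccc1O | starting material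
8 | 1-(benzyloxy)-4-bromo-2-methoxybenzene | COc1cc(Br)ccc1OCc1ccccc1 | intermediate
9 | [4-(benzyloxy)-3-methoxyphenyl]lithium (not isolated) | COc1cc([Li])ccc1OCc1ccccc1 | intermediate
10 | lithium [4-(benzyloxy)-3-methoxyphenyl]triisopropoxyborate (not isolated) | [Li+].COc1cc([B-](OC(C)C)(OC(C)C)OC(C)C)ccc1OCc1ccccc1 | intermediate
11 | [4-(benzyloxy)-3-methoxyphenyl]boronic acid | COc1cc(B(O)O)ccc1OCc1ccccc1 | intermediate
12 | diethyl [4-(benzyloxy)-3-methoxyphenyl]boronate | CCOB(OCC)c1ccc(OCc2ccccc2)c(OC)c1 | intermediate
13 | 5,7-bis(benzyloxy)chromenylium ion (not isolated) | c1cc2c(OCc3ccccc3)cc(OCc3ccccc3)cc2[o+]c1 | intermediate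
14 | (2S)-5,7-bis(benzyloxy)-2-[4-(benzyloxy)-3-methoxyphenyl]-2H-chromene | COc1cc([C@H]2Oc3cc(OCc4ccccc4)cc(OCc4ccccc4)c3C=C2)ccc1OCc1ccccc1 | intermediate
15 | cyclic O3,O4-osmate ester of 14, osmium on the face anti to the C2 aryl group (not isolated) | COc1cc([C@H]2Oc3cc(OCc4ccccc4)cc(OCc4ccccc4)c3[C@@H]5O[Os](=O)(=O)O[C@H]25)ccc1OCc1ccccc1 | intermediate
16 | (2R,3S,4S)-5,7-bis(benzyloxy)-2-[4-(benzyloxy)-3-methoxyphenyl]-3,4-dihydro-2H-chromene-3,4-diol (2,3-trans-3,4-cis) | COc1cc([C@H]2Oc3cc(OCc4ccccc4)cc(OCc4ccccc4)c3[C@H](O)[C@@H]2O)ccc1OCc1ccccc1 | intermediate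
17 | (2R,3S,4S)-3,5,7-tris(benzyloxy)-2-[4-(benzyloxy)-3-methoxyphenyl]-3,4-dihydro-2H-chromen-4-ol | COc1cc([C@H]2Oc3cc(OCc4ccccc4)cc(OCc4ccccc4)c3[C@H](O)[C@@H]2OCc2ccccc2)ccc1OCc1ccccc1 | intermediate
18 | (2R,3R)-3,5,7-tris(benzyloxy)-2-[4-(benzyloxy)-3-methoxyphenyl]-2,3-dihydro-4H-chromen-4-one | COc1cc([C@H]2Oc3cc(OCc4ccccc4)cc(OCc4ccccc4)c3C(=O)[C@@H]2OCc2ccccc2)ccc1OCc1ccccc1 | intermediate
19 | (2R,3R)-3,5,7-trihydroxy-2-(4-hydroxy-3-methoxyphenyl)-2,3-dihydro-4H-chromen-4-one | COc1cc([C@H]2Oc3cc(O)cc(O)c3C(=O)[C@@H]2O)ccc1O | intermediate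
20 | prenyl bromide (1-bromo-3-methylbut-2-ene) | CC(C)=CCBr | starting material
21 | (2R,3R)-3,5-dihydroxy-2-(4-hydroxy-3-methoxyphenyl)-7-[(3-methylbut-2-en-1-yl)oxy]-2,3-dihydro-4H-chromen-4-one | COc1cc([C@H]2Oc3cc(OCC=C(C)C)cc(O)c3C(=O)[C@@H]2O)ccc1O | target

Total step count: 13.
Longest linear sequence: 10 steps (steps 1–4 and 8–13, from phloroglucinol).

Steps most likely to fail

**Step 8, loss of enantiocontrol.** The strongly stabilised cation may undergo uncatalysed background addition. The product may also racemise by acid-induced ionisation of its C2–O1 bond.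
- The fallback sets out from boronic acid 11 and comes back to the route at 14. It sets C2 by conjugate addition instead of acetal substitution.
- Purchased 5,7-dihydroxychromone is benzylated (BnBr, K2CO3, DMF, 70 °C) to 5,7-bis(benzyloxy)-4H-chromen-4-one F1.
- Rhodium-catalysed asymmetric 1,4-addition of 11 to F1 ([Rh(OH)(cod)]2, an electron-poor MeO-BIPHEP-type bisphosphine, toluene/H2O, rt) should give (2S)-5,7-bis(benzyloxy)-2-[4-(benzyloxy)-3-methoxyphenyl]chroman-4-one F2.
- NaBH4 (THF/MeOH, 0 °C) reduces F2 to the 2,4-cis (2S,4S)-chroman-4-ol F3.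
- MsCl and Et3N (CH2Cl2, 0 °C) convert F3 into the 4-mesylate F4. F4 is not isolated and loses methanesulfonic acid in the basic medium to give 14 with C2 untouched.

**Step 10, poor discrimination between O3 and O4, or sluggish alkylation of the hindered diol.**
- The fallback sets out from 16 and comes back at 19. It drops the protecting group in favour of a chemoselective oxidation.
- DDQ (CH2Cl2/pH 7 buffer, rt) can abstract hydride only from the C4–H bond, which is activated by ring A. This should be slow, because the ring must first flip to align that bond, but the C3 carbinol cannot react. The product would be (2R,3R)-5,7-bis(benzyloxy)-2-[4-(benzyloxy)-3-methoxyphenyl]-3-hydroxy-2,3-dihydro-4H-chromen-4-one F5.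
- Hydrogenolysis of the three benzyl ethers of F5 (H2, Pd(OH)2/C, THF/MeOH) gives 19.

**Step 13, competing alkylation at O4', base-induced epimerisation through opening of the C2–O1 bond, or aerobic dehydrogenation of ring C.**
- The fallback sets out from 19 and comes back directly at 21. It activates the alcohol instead of the phenol.
- Mitsunobu etherification with 3-methylbut-2-en-1-ol, PPh3 and DIAD (THF, 0 °C) runs in a neutral medium. The most acidic phenol (7-OH) is the first to protonate the betaine and be alkylated, and the primary allylic alcohol is activated in preference to the hindered 3-OH.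
- No new compound is made on this way (entry F0).

Further compounds
F1 | step 8 | 5,7-bis(benzyloxy)-4H-chromen-4-one | O=c1ccoc2cc(OCc3ccccc3)cc(OCc3ccccc3)c12
F2 | step 8 | (2S)-5,7-bis(benzyloxy)-2-[4-(benzyloxy)-3-methoxyphenyl]chroman-4-one | COc1cc([C@H]2Oc3cc(OCc4ccccc4)cc(OCc4ccccc4)c3C(=O)C2)ccc1OCc1ccccc1
F3 | step 8 | (2S,4S)-5,7-bis(benzyloxy)-2-[4-(benzyloxy)-3-methoxyphenyl]chroman-4-ol (2,4-cis) | COc1cc([C@H]2Oc3cc(OCc4ccccc4)cc(OCc4ccccc4)c3[C@@H](O)C2)ccc1OCc1ccccc1
F4 | step 8 | (2S,4S)-5,7-bis(benzyloxy)-2-[4-(benzyloxy)-3-methoxyphenyl]chroman-4-yl methanesulfonate (not isolated) | COc1cc([C@H]2Oc3cc(OCc4ccccc4)cc(OCc4ccccc4)c3[C@@H](OS(C)(=O)=O)C2)ccc1OCc1ccccc1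
F5 | step 10 | (2R,3R)-5,7-bis(benzyloxy)-2-[4-(benzyloxy)-3-methoxyphenyl]-3-hydroxy-2,3-dihydro-4H-chromen-4-one | COc1cc([C@H]2Oc3cc(OCc4ccccc4)cc(OCc4ccccc4)c3C(=O)[C@@H]2O)ccc1OCc1ccccc1
F0 | step 13 | none | none
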